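## Retrosynthetic overview
1. The target is the symmetric CH2-bridged dimer of gigantol. No ring is formed, because all four benzene rings are bought (two orsellinate rings, two vanillyl rings).
2. Last step: global hydrogenolysis of four O-benzyl groups.
3. Key disconnection: the central Ar–CH2 bond is made by CO2 extrusion from the "homo-ester" ArCO2CH2Ar (new step). The carboxyl carbon fixes the crowded site (ortho to OMe and chain, para to O).
4. The homo-ester comes from ArCO2H and ArCH2OH, both made from one bibenzyl ester ArCO2Me (hydrolysis and reduction, then Mitsunobu).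
5. ArCO2Me comes from lateral lithiation of 4-O-benzyl-2-O-methyl methyl orsellinate and alkylation with O-benzylvanillyl bromide.

Assumption: the SMILES has no stereocentre and no hindered axis, so the target is achiral and there is no configuration to set.

Abbreviation: Ar = 4-(benzyloxy)-2-{2-[4-(benzyloxy)-3-methoxyphenyl]ethyl}-6-methoxyphenyl.

## Route

Step 1
Reactants: 1 methyl 2,4-dihydroxy-6-methylbenzoate (methyl orsellinate)
Product: 2 methyl 4-(benzyloxy)-2-hydroxy-6-methylbenzoate
Conditions: BnBr (1.05 equiv), K2CO3 (1.2 equiv), acetone, reflux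
Reagents that add atoms: benzyl bromide, BrCc1ccccc1
Why: Williamson etherification; the 2-OH is hydrogen-bonded to the ester C=O and less nucleophilic, so one equivalent of BnBr reacts at the free 4-OH.

Step 2
Reactants: 2 methyl 4-(benzyloxy)-2-hydroxy-6-methylbenzoate
Product: 3 methyl 4-(benzyloxy)-2-methoxy-6-methylbenzoate
Conditions: MeI (2 equiv), K2CO3 (2 equiv), DMF, 60 °C
Reagents that add atoms: iodomethane, CI
Why: Williamson O-methylation of the only remaining (chelated) phenol, which needs a polar solvent and heat but raises no selectivity issue.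

Step 3
Reactants: 4 [4-(benzyloxy)-3-methoxyphenyl]methanol (O-benzylvanillyl alcohol)
Product: 5 1-(benzyloxy)-4-(bromomethyl)-2-methoxybenzene
Conditions: PBr3 (0.4 equiv), Et2O, 0 °C; used directly
Reagents that add atoms: phosphorus tribromide, BrP(Br)Br
Why: PBr3 bromination (SN2 on the phosphite ester) of a primary benzylic alcohol; the labile electron-rich bromide is not stored.

Step 4
Reactants: 3 methyl 4-(benzyloxy)-2-methoxy-6-methylbenzoate; 5 1-(benzyloxy)-4-(bromomethyl)-2-methoxybenzene
Product: 7 methyl 4-(benzyloxy)-2-{2-[4-(benzyloxy)-3-methoxyphenyl]ethyl}-6-methoxybenzoate (ArCO2Me), via laterally lithiated toluate (benzylic organolithium) 6 (not isolated)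
Conditions: LDA (commercial solution, 1.15 equiv), THF, −78 °C, 30 min; then 5 (1.2 equiv), −78 → −20 °C
Reagents that add atoms: lithium diisopropylamide, CC(C)N([Li])C(C)C
Why: Lateral lithiation of the o-toluate by LDA, which delivers the lithium of 6 and leaves as diisopropylamine, gives the vinylogous ester enolate, and its SN2 alkylation with the reactive benzylic bromide builds the bibenzyl CH2–CH2 bond directly while the lithium departs as LiBr.

Step 5
Reactants: 7 ArCO2Me
Product: 8 (4-(benzyloxy)-2-{2-[4-(benzyloxy)-3-methoxyphenyl]ethyl}-6-methoxyphenyl)methanol (ArCH2OH)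
Conditions: LiAlH4 (1.5 equiv), THF, 0 °C → reflux; Na2SO4·10H2O quench (run on half of the batch of 7)
Reagents that add atoms: none
Why: Hydride reduction of the ester; the small hydride reaches the di-ortho-substituted carbonyl, aryl ethers are inert, and the neutral quench protects the acid-labile alcohol.

Step 6
Reactants: 7 ArCO2Me
Product: 10 4-(benzyloxy)-2-{2-[4-(benzyloxy)-3-methoxyphenyl]ethyl}-6-methoxybenzoic acid (ArCO2H), via potassium carboxylate ArCO2K 9 (not isolated)
Conditions: KOH (10 equiv), DMSO/H2O 4:1, 100 °C; then cold 1 M HCl to pH 3 (run on the other half of the batch of 7)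
Reagents that add atoms: potassium hydroxide, [K+].[OH-]
Why: Forcing saponification (BAc2) of a hindered benzoate; the carboxylate is stable in base, and cold, mild acidification avoids protodecarboxylation.

Step 7
Reactants: 8 ArCH2OH; 10 ArCO2H
Product: 11 homo-ester ArCO2CH2Ar (the ester of acid 10 with alcohol 8)
Conditions: PPh3 (1.3 equiv), DIAD (1.3 equiv), THF, 0 °C → rt
Reagents that add atoms: none
Why: Mitsunobu esterification; the bond forms by carboxylate attack on the activated benzylic carbon, so the hindered carbonyl of 10 is never attacked and no acid touches 8.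

Step 8
Reactants: 11 ArCO2CH2Ar
Product: 15 bis(4-(benzyloxy)-2-{2-[4-(benzyloxy)-3-methoxyphenyl]ethyl}-6-methoxyphenyl)methane (ArCH2Ar), via [(DPEphos)Pd(η3-CH2Ar)]+ ArCO2− ion pair 12 (not isolated), via arylsilver(I) Ar–Ag 13 (not isolated), via (DPEphos)Pd(Ar)(CH2Ar) 14 (not isolated)
Conditions: Pd2(dba)3 (2.5 mol %), DPEphos (6 mol %), Ag2CO3 (5 mol %), 2,6-lutidine (20 mol %), 4 Å MS, dry NMP, 120 °C, Ar
Reagents that add atoms: none
Why: Proposed new method: redox-neutral, halide-free CO2 extrusion from a benzyl arenecarboxylate by cooperative Pd(0)/Ag(I) catalysis. Pd(0)/DPEphos ionises the very electron-rich benzylic C–O bond of 11, as in Pd-catalysed benzylic substitution of benzyl esters, to give ion pair 12. The released electron-rich, di-ortho-substituted carboxylate belongs to the class that decarboxylates most easily at silver; it loses CO2 at Ag(I) to give 13, with the metal on the carbon that carried the carboxyl group, so the coupling is regiospecific. Transmetalation to the benzyl-Pd cation gives 14, and the wide-bite-angle ligand drives C(sp2)–C(sp3) reductive elimination to 15, returning both catalytic metals and the ligand, which are the only source of the Pd, Ag and phosphine in 12–14. Ag(I) turns over because no halide is present, protodecarboxylation is starved because the neutral ester carries no proton source, collapse of 12 back to 11 is degenerate, and lutidine buffers stray acid that would start cationic Friedel–Crafts chemistry. The closest known reaction types are decarboxylative benzylation of benzyl β-keto esters and propiolates, intramolecular decarboxylative allylation of allyl nitrobenzoates, and Pd/Ag decarboxylative biaryl coupling of benzoates with aryl triflates. To my knowledge, CO2 extrusion from the benzyl ester of an electron-rich alkoxybenzoic acid to give a diarylmethane has not been shown.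

Step 9
Reactants: 15 ArCH2Ar
Product: 16 4,4'-methylenebis{3-[2-(4-hydroxy-3-methoxyphenyl)ethyl]-5-methoxyphenol} (target CNP0079383.0)
Conditions: H2 (1 atm), 10 % Pd/C, EtOAc/MeOH 1:1, rt
Reagents that add atoms: none
Why: Catalytic hydrogenolysis cleaves the four benzyl aryl ethers, while methyl ethers and the diarylmethane and bibenzyl C–C bonds are inert; no stereocentre is involved.

## Compound list
1 | methyl 2,4-dihydroxy-6-methylbenzoate (methyl orsellinate) | COC(=O)c1c(C)cc(O)cc1O | starting material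
2 | methyl 4-(benzyloxy)-2-hydroxy-6-methylbenzoate | COC(=O)c1c(C)cc(OCc2ccccc2)cc1O | intermediate
3 | methyl 4-(benzyloxy)-2-methoxy-6-methylbenzoate | COC(=O)c1c(C)cc(OCc2ccccc2)cc1OC | intermediate
4 | [4-(benzyloxy)-3-methoxyphenyl]methanol | COc1cc(CO)ccc1OCc1ccccc1 | starting material
5 | 1-(benzyloxy)-4-(bromomethyl)-2-methoxybenzene | COc1cc(CBr)ccc1OCc1ccccc1 | intermediate
6 | laterally lithiated toluate (benzylic organolithium formed from 3 and LDA) | COC(=O)c1c(C[Li])cc(OCc2ccccc2)cc1OC | intermediate (not isolated)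
7 | methyl 4-(benzyloxy)-2-{2-[4-(benzyloxy)-3-methoxyphenyl]ethyl}-6-methoxybenzoate (ArCO2Me) | COC(=O)c1c(CCc2ccc(OCc3ccccc3)c(OC)c2)cc(OCc2ccccc2)cc1OC | intermediate
8 | (4-(benzyloxy)-2-{2-[4-(benzyloxy)-3-methoxyphenyl]ethyl}-6-methoxyphenyl)methanol (ArCH2OH) | OCc1c(CCc2ccc(OCc3ccccc3)c(OC)c2)cc(OCc2ccccc2)cc1OC | intermediate
9 | potassium 4-(benzyloxy)-2-{2-[4-(benzyloxy)-3-methoxyphenyl]ethyl}-6-methoxybenzoate (ArCO2K) | [K+].[O-]C(=O)c1c(CCc2ccc(OCc3ccccc3)c(OC)c2)cc(OCc2ccccc2)cc1OC | intermediate (not isolated)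
10 | 4-(benzyloxy)-2-{2-[4-(benzyloxy)-3-methoxyphenyl]ethyl}-6-methoxybenzoic acid (ArCO2H) | OC(=O)c1c(CCc2ccc(OCc3ccccc3)c(OC)c2)cc(OCc2ccccc2)cc1OC | intermediate
11 | homo-ester ArCO2CH2Ar | O=C(OCc1c(CCc2ccc(OCc3ccccc3)c(OC)c2)cc(OCc2ccccc2)cc1OC)c1c(CCc2ccc(OCc3ccccc3)c(OC)c2)cc(OCc2ccccc2)cc1OC | intermediate
12 | [(DPEphos)Pd(η3-CH2Ar)]+ ArCO2− ion pair (Pd and ligand from the catalyst; ligand written as a dot-joined component) | [Pd+]Cc1c(CCc2ccc(OCc3ccccc3)c(OC)c2)cc(OCc2ccccc2)cc1OC.[O-]C(=O)c1c(CCc2ccc(OCc3ccccc3)c(OC)c2)cc(OCc2ccccc2)cc1OC.c1ccc(cc1)P(c1ccccc1)c1ccccc1Oc1ccccc1P(c1ccccc1)c1ccccc1 | intermediate (not isolated)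
13 | arylsilver(I) Ar–Ag (Ag from the co-catalyst) | [Ag]c1c(CCc2ccc(OCc3ccccc3)c(OC)c2)cc(OCc2ccccc2)cc1OC | intermediate (not isolated)
14 | (DPEphos)Pd(Ar)(CH2Ar) (Pd and ligand from the catalyst; ligand written as a dot-joined component) | COc1cc(OCc2ccccc2)cc(CCc2ccc(OCc3ccccc3)c(OC)c2)c1[Pd]Cc1c(CCc2ccc(OCc3ccccc3)c(OC)c2)cc(OCc2ccccc2)cc1OC.c1ccc(cc1)P(c1ccccc1)c1ccccc1Oc1ccccc1P(c1ccccc1)c1ccccc1 | intermediate (not isolated)
15 | bis(4-(benzyloxy)-2-{2-[4-(benzyloxy)-3-methoxyphenyl]ethyl}-6-methoxyphenyl)methane (ArCH2Ar) | COc1cc(OCc2ccccc2)cc(CCc2ccc(OCc3ccccc3)c(OC)c2)c1Cc1c(CCc2ccc(OCc3ccccc3)c(OC)c2)cc(OCc2ccccc2)cc1OC | intermediate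
16 | 4,4'-methylenebis{3-[2-(4-hydroxy-3-methoxyphenyl)ethyl]-5-methoxyphenol} (achiral) | COc1cc(CCc2cc(O)cc(OC)c2Cc2c(CCc3ccc(O)c(OC)c3)cc(O)cc2OC)ccc1O | target

## Step count
Total step count: 9.
Longest linear sequence: 7 (steps 1, 2, 4, 5 or 6, 7, 8, 9).

## Steps most likely to fail

**Step 8 (the new CO2 extrusion).** The risks are slow decarboxylation, protodemetalation to ArH, and cationic Friedel–Crafts oligomers. The fallback uses known chemistry, sets out from 10 and 8, and comes back at 15. Acid 10 undergoes metal-free ipso-iododecarboxylation (I2, K3PO4, MeCN, 100 °C) to give the aryl iodide F1. Alcohol 8 is oxidised with MnO2 (CH2Cl2, rt) to the benzaldehyde F2. Iodine–lithium exchange on F1 (n-BuLi, THF, −78 °C) gives the aryllithium F3, which adds to F2 to give the symmetrical diarylcarbinol F4. Ionic hydrogenation of this doubly activated benzhydrol (Et3SiH, TFA, CH2Cl2, −20 °C) gives 15.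

**Step 4 (toluate alkylation).** The risks are self-condensation of the anion, dialkylation, and decomposition or Wurtz coupling of the labile bromide. The fallback sets out from 3 and comes back at 10. Anion 6 (from 3 and LDA, as in step 4) is trapped at −78 °C with commercial 4-(benzyloxy)-3-methoxybenzaldehyde, a stable and much faster electrophile. The alkoxide lactonises onto the ester to give the racemic 3-aryl-3,4-dihydroisocoumarin F5. t-BuOK in DMSO opens F5 by E1cB elimination to the (E)-stilbene-2-carboxylic acid F6, which destroys the transient stereocentre. Diimide (TsNHNH2, NaOAc, DME/H2O, reflux) saturates the alkene without touching the benzyl ethers and gives 10. The portion needed as 8 is then made from 10 with LiAlH4, so 7 is bypassed.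

**Step 7 (Mitsunobu coupling of a hindered acid with an ionisable benzylic alcohol).** The risks are ionisation of the activated alcohol followed by Friedel–Crafts side products, and difficult separation. The fallback sets out from 8 and 10 and comes back at 11. Alcohol 8 is converted into the benzyl chloride F7 (SOCl2, 2,6-lutidine, CH2Cl2, −20 °C, used crude). Acid 10 is converted into the caesium carboxylate F8 (Cs2CO3, DMF). SN2 O-alkylation of F8 with F7 in DMF at rt gives 11.

## Further compounds
F1 | step 8 | 5-(benzyloxy)-1-{2-[4-(benzyloxy)-3-methoxyphenyl]ethyl}-2-iodo-3-methoxybenzene (Ar–I) | Ic1c(CCc2ccc(OCc3ccccc3)c(OC)c2)cc(OCc2ccccc2)cc1OC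
F2 | step 8 | 4-(benzyloxy)-2-{2-[4-(benzyloxy)-3-methoxyphenyl]ethyl}-6-methoxybenzaldehyde (ArCHO) | O=Cc1c(CCc2ccc(OCc3ccccc3)c(OC)c2)cc(OCc2ccccc2)cc1OC
F3 | step 8 | aryllithium Ar–Li | [Li]c1c(CCc2ccc(OCc3ccccc3)c(OC)c2)cc(OCc2ccccc2)cc1OC
F4 | step 8 | diarylcarbinol Ar2CHOH (carbinol carbon not stereogenic) | OC(c1c(CCc2ccc(OCc3ccccc3)c(OC)c2)cc(OCc2ccccc2)cc1OC)c1c(CCc2ccc(OCc3ccccc3)c(OC)c2)cc(OCc2ccccc2)cc1OC
F5 | step 4 | rac-6-(benzyloxy)-3-[4-(benzyloxy)-3-methoxyphenyl]-8-methoxy-3,4-dihydro-1H-isochromen-1-one | O=C1OC(c2ccc(OCc3ccccc3)c(OC)c2)Cc2cc(OCc3ccccc3)cc(OC)c12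
F6 | step 4 | 4-(benzyloxy)-2-{(E)-2-[4-(benzyloxy)-3-methoxyphenyl]ethenyl}-6-methoxybenzoic acid | OC(=O)c1c(/C=C/c2ccc(OCc3ccccc3)c(OC)c2)cc(OCc2ccccc2)cc1OC
F7 | step 7 | benzyl chloride ArCH2Cl | ClCc1c(CCc2ccc(OCc3ccccc3)c(OC)c2)cc(OCc2ccccc2)cc1OC
F8 | step 7 | caesium carboxylate ArCO2Cs | [Cs+].[O-]C(=O)c1c(CCc2ccc(OCc3ccccc3)c(OC)c2)cc(OCc2ccccc2)cc1OC
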